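**Plan**

- Retrosynthesis: after removal of five benzyl ethers, each outer ring is cut at its aryl–acyl bond and the neighbouring aryl–oxygen bond (ring A: C1–C(=O) and C2–O; ring C: C5'–C(=O) and C6'–O), leaving two arynes and two molecules of butanoic acid.
- Enabling feature: in ring A (C1 butanoyl, C2 OH, C3 Me, C4 OMe, C5 CH2, C6 OH) the pair C1/C2 lies between oxygenated C6 and methylated C3. In ring C (C1' CH2, C2' OH, C3' Me, C4' OMe, C5' butanoyl, C6' OH) the pair C5'/C6' lies between C4'–OMe and C1'–CH2. Each is an unsymmetrical 3-alkoxyaryne with the alkoxy group next to the future acyl carbon.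
- Further cuts: the two ArCH2–Ar bonds to the central ring B (o-quinone methide alkylation of 2,4,6-trihydroxyacetophenone), then both outer rings back to one formylated 2-methylphloroglucinol, 3.
- Forward: no ring is built. Aldehyde 3 is turned into the two regioisomeric silyl carbamate Mannich bases 10 (ring A) and 16 (ring C); ring C and then ring A are joined to ring B; benzylation, carbamate-to-triflate exchange, twofold aryne insertion and hydrogenolysis follow.
- Stereochemistry: the target has no stereocentre, so none has to be set.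

Key step: step 16

Remark: read atom by atom, the two outer rings are constitutional isomers (butanoyl between two hydroxyls in ring A, between hydroxyl and methoxy in ring C), so two different silyl triflate units are built; in step 16 the two insertions may occur in either order and one order is drawn.

**Route**

Step 1
Reactants: 1 2-methylbenzene-1,3,5-triol
Product: 3 2,4,6-trihydroxy-3-methylbenzaldehyde, via aryl iminium chloride 2 (not isolated)
Conditions: POCl3, DMF, EtOAc, 0 °C to rt; then H2O, 60 °C
Reagents that add atoms: N,N-dimethylformamide, CN(C)C=O; water, O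
Why: Vilsmeier–Haack formylation of the electron-rich ring at one of its two equivalent free positions should stop after one formyl group because that group deactivates the ring, and hydrolysis of 2 releases the aldehyde.

Step 2
Reactants: 3 2,4,6-trihydroxy-3-methylbenzaldehyde
Product: 4 4,6-bis(benzyloxy)-2-hydroxy-3-methylbenzaldehyde
Conditions: BnBr (2.05 equiv), K2CO3 (2.2 equiv), DMF, 0 °C to rt
Reagents that add atoms: benzyl bromide, BrCc1ccccc1
Why: Williamson etherification under weak base should take the most acidic para-hydroxyl and then the less hindered ortho-hydroxyl, while the hydroxyl wedged between formyl and methyl stays hydrogen-bonded to the carbonyl and remains free.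

Step 3
Reactants: 4 4,6-bis(benzyloxy)-2-hydroxy-3-methylbenzaldehyde
Product: 5 4,6-bis(benzyloxy)-2-methoxy-3-methylbenzaldehyde
Conditions: MeI (5 equiv), K2CO3 (3 equiv), DMF, 50 °C
Reagents that add atoms: iodomethane, CI
Why: Williamson methylation of the last, chelated hydroxyl under more forcing conditions places the methyl ether next to the ring methyl, the position that becomes C4–OMe of ring A.

Step 4
Reactants: 5 4,6-bis(benzyloxy)-2-methoxy-3-methylbenzaldehyde
Product: 6 4,6-dihydroxy-2-methoxy-3-methylbenzaldehyde
Conditions: H2 (1 atm), 10% Pd/C, EtOAc, rt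
Reagents that add atoms: none
Why: Catalytic hydrogenolysis should cleave both benzyl ethers while the strongly donor-substituted (vinylogous ester type) aldehyde and the methyl ether persist.

Step 5
Reactants: 6 4,6-dihydroxy-2-methoxy-3-methylbenzaldehyde
Product: 7 4-formyl-5-hydroxy-3-methoxy-2-methylphenyl N-isopropylcarbamate
Conditions: i-PrNCO (1.05 equiv), Et3N (0.1 equiv), CH2Cl2, 0 °C to rt
Reagents that add atoms: isopropyl isocyanate, CC(C)N=C=O
Why: Base-catalysed addition of a phenol to an isocyanate (carbamoylation) should occur at the para-hydroxyl, because the ortho-hydroxyl is tied up in a hydrogen bond to the formyl group.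

Step 6
Reactants: 7 4-formyl-5-hydroxy-3-methoxy-2-methylphenyl N-isopropylcarbamate
Product: 8 4-[(dimethylamino)methyl]-5-hydroxy-3-methoxy-2-methylphenyl N-isopropylcarbamate
Conditions: Me2NH (2 M in THF, 3 equiv), AcOH, NaBH(OAc)3, ClCH2CH2Cl, rt
Reagents that add atoms: dimethylamine, CNC
Why: Reductive amination under weakly acidic conditions converts the salicylaldehyde into an ortho-hydroxybenzyl dimethylamine (phenolic Mannich base) and should leave the N–H carbamate untouched.

Step 7
Reactants: 8 4-[(dimethylamino)methyl]-5-hydroxy-3-methoxy-2-methylphenyl N-isopropylcarbamate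
Product: 10 4-[(dimethylamino)methyl]-5-hydroxy-3-methoxy-2-methyl-6-(trimethylsilyl)phenyl N-isopropylcarbamate, via bis(trimethylsilyl) derivative 9 (not isolated)
Conditions: TMSOTf (2.2 equiv), TMEDA, Et2O, 0 °C to rt; n-BuLi (3.3 equiv), −78 °C; sat. aq. NH4Cl, MeOH
Reagents that add atoms: trimethylsilyl trifluoromethanesulfonate, C[Si](C)(C)OS(=O)(=O)C(F)(F)F
Why: Directed ortho-metalation of the transiently N,O-silylated carbamate should lithiate the only ring C–H, and a 1,3 O-to-C silyl shift (retro-Brook rearrangement) from the adjacent silyl ether then places the trimethylsilyl group on that carbon.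

Step 8
Reactants: 3 2,4,6-trihydroxy-3-methylbenzaldehyde
Product: 11 2,6-dihydroxy-4-methoxy-3-methylbenzaldehyde
Conditions: MeI (1.0 equiv), K2CO3 (1.0 equiv), DMF, 0 °C
Reagents that add atoms: iodomethane, CI
Why: Williamson methylation with one equivalent of base and electrophile should select the most acidic, non-chelated para-hydroxyl.

Step 9
Reactants: 11 2,6-dihydroxy-4-methoxy-3-methylbenzaldehyde
Product: 12 3-bromo-2,6-dihydroxy-4-methoxy-5-methylbenzaldehyde
Conditions: NBS (1.0 equiv), MeCN, 0 °C
Reagents that add atoms: N-bromosuccinimide, O=C1CCC(=O)N1Br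
Why: Electrophilic aromatic bromination can only enter the single free ring position between methoxy and hydroxyl, which fixes where silicon will later sit.

Step 10
Reactants: 12 3-bromo-2,6-dihydroxy-4-methoxy-5-methylbenzaldehyde
Product: 13 4-bromo-2-[(dimethylamino)methyl]-5-methoxy-6-methylbenzene-1,3-diol
Conditions: Me2NH (2 M in THF, 3 equiv), AcOH, NaBH(OAc)3, ClCH2CH2Cl, rt
Reagents that add atoms: dimethylamine, CNC
Why: Reductive amination as in step 6 should give the phenolic Mannich base with the aryl bromide intact.

Step 11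
Reactants: 13 4-bromo-2-[(dimethylamino)methyl]-5-methoxy-6-methylbenzene-1,3-diol
Product: 16 2-[(dimethylamino)methyl]-3-hydroxy-5-methoxy-4-methyl-6-(trimethylsilyl)phenyl N-isopropylcarbamate, via bis(trimethylsilyl) ether 14 (not isolated), via lithium phenoxide 15 (not isolated)
Conditions: (Me3Si)2NH, THF, 65 °C, then concentration; n-BuLi (1.1 equiv), THF, −78 °C; i-PrNCO (1.1 equiv), −78 to 0 °C; sat. aq. NH4Cl, MeOH
Reagents that add atoms: hexamethyldisilazane, C[Si](C)(C)N[Si](C)(C)C; isopropyl isocyanate, CC(C)N=C=O
Why: Bromine–lithium exchange followed by retro-Brook rearrangement can only move the silyl ether ortho to the lithiated carbon, so the phenoxide next to silicon (15) is formed unambiguously and is the oxygen carbamoylated by the isocyanate, while the other silyl ether falls off on work-up.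

Step 12
Reactants: 16 2-[(dimethylamino)methyl]-3-hydroxy-5-methoxy-4-methyl-6-(trimethylsilyl)phenyl N-isopropylcarbamate; 17 2,4,6-trihydroxyacetophenone
Product: 20 ring B–ring C diarylmethane, via ammonium iodide 18 (not isolated), via ring C quinone methide 19 (not isolated)
Conditions: MeI (5 equiv), MeCN, rt, then evaporation; 17 (3 equiv), NaHCO3 (2 equiv), DMF, 50 °C
Reagents that add atoms: none
Why: N-Methylation gives a benzylic ammonium phenol that loses trimethylamine under mild base to an o-quinone methide, and conjugate addition of the phloroacetophenone carbon nucleophile (in excess to prevent double alkylation) with rearomatisation should give the diarylmethane.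

Step 13
Reactants: 10 4-[(dimethylamino)methyl]-5-hydroxy-3-methoxy-2-methyl-6-(trimethylsilyl)phenyl N-isopropylcarbamate; 20 ring B–ring C diarylmethane
Product: 23 trimeric pentaphenol biscarbamate, via ammonium iodide 21 (not isolated), via ring A quinone methide 22 (not isolated)
Conditions: MeI (5 equiv), MeCN, rt, then evaporation; 20 (1.0 equiv), NaHCO3 (2 equiv), DMF, 50 °C
Reagents that add atoms: none
Why: The same o-quinone methide C-alkylation now has only one nucleophilic carbon available, the last free position of ring B, since ring C in 20 is fully substituted.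

Step 14
Reactants: 23 trimeric pentaphenol biscarbamate
Product: 24 penta-O-benzyl biscarbamate
Conditions: BnBr (8 equiv), K2CO3 (8 equiv), DMF, rt to 40 °C
Reagents that add atoms: benzyl bromide, BrCc1ccccc1
Why: Williamson benzylation in a dipolar aprotic solvent should etherify all five phenols at oxygen, and K2CO3 near ambient temperature is expected to be too weak to cleave the N–H carbamates or to disturb the aryl–silicon bonds.

Step 15
Reactants: 24 penta-O-benzyl biscarbamate
Product: 26 bis[2-(trimethylsilyl)aryl triflate], via bisphenol 25 (not isolated)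
Conditions: DBU (3 equiv), Et2NH (3 equiv), MeCN, 40 °C; then PhNTf2 (3 equiv), 40 °C
Reagents that add atoms: N-phenylbis(trifluoromethanesulfonimide), O=S(=O)(N(c1ccccc1)S(=O)(=O)C(F)(F)F)C(F)(F)F
Why: The N–H carbamates are cleaved by E1cB loss of isopropyl isocyanate (trapped by Et2NH as a urea) and the liberated phenoxides are triflated in the same pot, the usual last operation in making 2-(trimethylsilyl)aryl triflates.

Step 16
Reactants: 26 bis[2-(trimethylsilyl)aryl triflate]; 27 butanoic acid
Product: 31 penta-O-benzyl ether of the target, via ring A aryne 28 (not isolated), via monoketone 29 (not isolated), via ring C aryne 30 (not isolated)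
Conditions: CsF (10 equiv), 27 (4 equiv), THF (0.02 M), 125 °C, sealed tube
Reagents that add atoms: none
Why: Fluoride attacks each trimethylsilyl group and triflate departs, generating in turn the ring A aryne (C1≡C2) and the ring C aryne (C5'≡C6'); caesium butanoate adds through oxygen to C2 and to C6', and the aryl anion left at C1 or C5' attacks the adjacent ester carbonyl to give a four-membered alkoxide that opens to the ortho-acyl phenoxide, so the C2–O/C1–C(=O) and C6'–O/C5'–C(=O) bonds are formed. The closest known reaction is the CsF-mediated insertion of arynes from 2-(trimethylsilyl)aryl triflates into the C–O bond of carboxylic acids, which gives ortho-hydroxyaryl ketones in hot THF. No ring remains in the product (the only closure is the transient four-membered ring, formed by 4-exo-trig attack of the aryl anion on the ester C=O) and no stereocentre is created. The step needs regioselective oxygen attack: the benzyloxy group on C6 (ring A) and the methoxy group on C4' (ring C) polarise the triple bond by induction so that the nucleophile enters at the remote aryne carbon and the charge develops next to the alkoxy group, overriding the C3 methyl and the C1' benzylic substituent on the other side. It also needs acyl transfer to outrun protonation and butanoate to outrun other nucleophiles: excess CsF keeps the acid as its caesium salt, THF offers no acidic C–H, the sparingly soluble fluoride releases the arynes slowly at high dilution, and the surplus of butanoate competes with the product phenoxides and with neighbouring ether oxygens.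

Step 17
Reactants: 31 penta-O-benzyl ether of the target
Product: 32 target, 1-[3-[(3-butanoyl-2,4-dihydroxy-6-methoxy-5-methylphenyl)methyl]-5-[(3-butanoyl-2,6-dihydroxy-4-methoxy-5-methylphenyl)methyl]-2,4,6-trihydroxyphenyl]ethanone
Conditions: H2 (1 atm), 10% Pd/C, EtOAc–MeOH, rt
Reagents that add atoms: none
Why: Catalytic hydrogenolysis should remove the five benzyl ethers, while the three aryl ketones (each flanked by ortho-oxygens) and the diarylmethane bridges are not expected to be reduced under these conditions.

**Compound list**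

1 | 2-methylbenzene-1,3,5-triol | Cc1c(O)cc(O)cc1O | starting material
2 | N-methyl-N-[(2,4,6-trihydroxy-3-methylphenyl)methylidene]methanaminium chloride (not isolated) | C[N+](C)=Cc1c(O)c(C)c(O)cc1O.[Cl-] | intermediate
3 | 2,4,6-trihydroxy-3-methylbenzaldehyde | O=Cc1c(O)c(C)c(O)cc1O | intermediate
4 | 4,6-bis(benzyloxy)-2-hydroxy-3-methylbenzaldehyde | O=Cc1c(O)c(C)c(OCc2ccccc2)cc1OCc1ccccc1 | intermediate
5 | 4,6-bis(benzyloxy)-2-methoxy-3-methylbenzaldehyde | O=Cc1c(OC)c(C)c(OCc2ccccc2)cc1OCc1ccccc1 | intermediate
6 | 4,6-dihydroxy-2-methoxy-3-methylbenzaldehyde | O=Cc1c(OC)c(C)c(O)cc1O | intermediate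
7 | 4-formyl-5-hydroxy-3-methoxy-2-methylphenyl N-isopropylcarbamate | O=Cc1c(OC)c(C)c(OC(=O)NC(C)C)cc1O | intermediate
8 | 4-[(dimethylamino)methyl]-5-hydroxy-3-methoxy-2-methylphenyl N-isopropylcarbamate | CN(C)Cc1c(OC)c(C)c(OC(=O)NC(C)C)cc1O | intermediate
9 | N,O-bis(trimethylsilyl) derivative of 8 (silyl ether and N-silyl carbamate; not isolated) | CN(C)Cc1c(OC)c(C)c(OC(=O)N(C(C)C)[Si](C)(C)C)cc1O[Si](C)(C)C | intermediate
10 | 4-[(dimethylamino)methyl]-5-hydroxy-3-methoxy-2-methyl-6-(trimethylsilyl)phenyl N-isopropylcarbamate (ring A unit) | CN(C)Cc1c(OC)c(C)c(OC(=O)NC(C)C)c([Si](C)(C)C)c1O | intermediate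
11 | 2,6-dihydroxy-4-methoxy-3-methylbenzaldehyde | O=Cc1c(O)c(C)c(OC)cc1O | intermediate
12 | 3-bromo-2,6-dihydroxy-4-methoxy-5-methylbenzaldehyde | O=Cc1c(O)c(C)c(OC)c(Br)c1O | intermediate
13 | 4-bromo-2-[(dimethylamino)methyl]-5-methoxy-6-methylbenzene-1,3-diol | CN(C)Cc1c(O)c(C)c(OC)c(Br)c1O | intermediate
14 | bis(trimethylsilyl) ether of 13 (not isolated) | CN(C)Cc1c(O[Si](C)(C)C)c(C)c(OC)c(Br)c1O[Si](C)(C)C | intermediate
15 | lithium 2-[(dimethylamino)methyl]-5-methoxy-4-methyl-6-(trimethylsilyl)-3-(trimethylsilyloxy)phenoxide (not isolated) | CN(C)Cc1c(O[Si](C)(C)C)c(C)c(OC)c([Si](C)(C)C)c1[O-].[Li+] | intermediate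
16 | 2-[(dimethylamino)methyl]-3-hydroxy-5-methoxy-4-methyl-6-(trimethylsilyl)phenyl N-isopropylcarbamate (ring C unit) | CN(C)Cc1c(O)c(C)c(OC)c([Si](C)(C)C)c1OC(=O)NC(C)C | intermediate
17 | 2,4,6-trihydroxyacetophenone | CC(=O)c1c(O)cc(O)cc1O | starting material
18 | trimethylammonium iodide of 16 (not isolated) | C[N+](C)(C)Cc1c(O)c(C)c(OC)c([Si](C)(C)C)c1OC(=O)NC(C)C.[I-] | intermediate
19 | ring C o-quinone methide: 3-methoxy-4-methyl-6-methylidene-5-oxo-2-(trimethylsilyl)cyclohexa-1,3-dien-1-yl N-isopropylcarbamate (not isolated) | C=C1C(=O)C(C)=C(OC)C([Si](C)(C)C)=C1OC(=O)NC(C)C | intermediate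
20 | ring B–ring C diarylmethane: 2-[(3-acetyl-2,4,6-trihydroxyphenyl)methyl]-3-hydroxy-5-methoxy-4-methyl-6-(trimethylsilyl)phenyl N-isopropylcarbamate | CC(=O)c1c(O)cc(O)c(Cc2c(O)c(C)c(OC)c([Si](C)(C)C)c2OC(=O)NC(C)C)c1O | intermediate
21 | trimethylammonium iodide of 10 (not isolated) | C[N+](C)(C)Cc1c(OC)c(C)c(OC(=O)NC(C)C)c([Si](C)(C)C)c1O.[I-] | intermediate
22 | ring A o-quinone methide: 3-methoxy-2-methyl-4-methylidene-5-oxo-6-(trimethylsilyl)cyclohexa-1,3-dien-1-yl N-isopropylcarbamate (not isolated) | C=C1C(OC)=C(C)C(OC(=O)NC(C)C)=C([Si](C)(C)C)C1=O | intermediate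
23 | trimeric pentaphenol biscarbamate: 2,4,6-trihydroxyacetophenone (ring B) bearing at C3 the ring C benzyl group [2-hydroxy-4-methoxy-3-methyl-5-(trimethylsilyl)-6-(isopropylcarbamoyloxy)benzyl] and at C5 the ring A benzyl group [2-hydroxy-6-methoxy-5-methyl-3-(trimethylsilyl)-4-(isopropylcarbamoyloxy)benzyl] | CC(=O)c1c(O)c(Cc2c(OC)c(C)c(OC(=O)NC(C)C)c([Si](C)(C)C)c2O)c(O)c(Cc2c(O)c(C)c(OC)c([Si](C)(C)C)c2OC(=O)NC(C)C)c1O | intermediate
24 | penta-O-benzyl biscarbamate: 23 with all five phenols as benzyl ethers | CC(=O)c1c(OCc2ccccc2)c(Cc2c(OC)c(C)c(OC(=O)NC(C)C)c([Si](C)(C)C)c2OCc2ccccc2)c(OCc2ccccc2)c(Cc2c(OCc3ccccc3)c(C)c(OC)c([Si](C)(C)C)c2OC(=O)NC(C)C)c1OCc1ccccc1 | intermediate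
25 | bisphenol: 24 with both carbamates cleaved to hydroxyls (not isolated) | CC(=O)c1c(OCc2ccccc2)c(Cc2c(OC)c(C)c(O)c([Si](C)(C)C)c2OCc2ccccc2)c(OCc2ccccc2)c(Cc2c(OCc3ccccc3)c(C)c(OC)c([Si](C)(C)C)c2O)c1OCc1ccccc1 | intermediate
26 | bis[2-(trimethylsilyl)aryl triflate]: 2,4,6-tris(benzyloxy)acetophenone bearing at C3 the ring C group [2-(benzyloxy)-4-methoxy-3-methyl-5-(trimethylsilyl)-6-(triflyloxy)benzyl] and at C5 the ring A group [2-(benzyloxy)-6-methoxy-5-methyl-3-(trimethylsilyl)-4-(triflyloxy)benzyl] | CC(=O)c1c(OCc2ccccc2)c(Cc2c(OC)c(C)c(OS(=O)(=O)C(F)(F)F)c([Si](C)(C)C)c2OCc2ccccc2)c(OCc2ccccc2)c(Cc2c(OCc3ccccc3)c(C)c(OC)c([Si](C)(C)C)c2OS(=O)(=O)C(F)(F)F)c1OCc1ccccc1 | intermediate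
27 | butanoic acid | CCCC(=O)O | starting material
28 | ring A aryne: 26 with the ring A silyl and triflate groups replaced by a C1≡C2 triple bond (not isolated) | CC(=O)c1c(OCc2ccccc2)c(CC4=C(OCc2ccccc2)C#CC(C)=C4OC)c(OCc2ccccc2)c(Cc2c(OCc3ccccc3)c(C)c(OC)c([Si](C)(C)C)c2OS(=O)(=O)C(F)(F)F)c1OCc1ccccc1 | intermediate
29 | monoketone: ring A carries C1 butanoyl and C2 hydroxyl, ring C is still the silyl triflate (not isolated) | CC(=O)c1c(OCc2ccccc2)c(Cc2c(OC)c(C)c(O)c(C(=O)CCC)c2OCc2ccccc2)c(OCc2ccccc2)c(Cc2c(OCc3ccccc3)c(C)c(OC)c([Si](C)(C)C)c2OS(=O)(=O)C(F)(F)F)c1OCc1ccccc1 | intermediate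
30 | ring C aryne: 29 with the ring C silyl and triflate groups replaced by a C5'≡C6' triple bond (not isolated) | CC(=O)c1c(OCc2ccccc2)c(Cc2c(OC)c(C)c(O)c(C(=O)CCC)c2OCc2ccccc2)c(OCc2ccccc2)c(CC4=C(OCc3ccccc3)C(C)=C(OC)C#C4)c1OCc1ccccc1 | intermediate
31 | penta-O-benzyl ether of the target: 2,4,6-tris(benzyloxy)acetophenone bearing at C3 the ring C group [2-(benzyloxy)-5-butanoyl-6-hydroxy-4-methoxy-3-methylbenzyl] and at C5 the ring A group [2-(benzyloxy)-3-butanoyl-4-hydroxy-6-methoxy-5-methylbenzyl] | CC(=O)c1c(OCc2ccccc2)c(Cc2c(OC)c(C)c(O)c(C(=O)CCC)c2OCc2ccccc2)c(OCc2ccccc2)c(Cc2c(OCc3ccccc3)c(C)c(OC)c(C(=O)CCC)c2O)c1OCc1ccccc1 | intermediate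
32 | 1-[3-[(3-butanoyl-2,4-dihydroxy-6-methoxy-5-methylphenyl)methyl]-5-[(3-butanoyl-2,6-dihydroxy-4-methoxy-5-methylphenyl)methyl]-2,4,6-trihydroxyphenyl]ethanone | CCCC(=O)c1c(O)c(C)c(OC)c(Cc2c(O)c(Cc3c(O)c(C)c(OC)c(C(=O)CCC)c3O)c(O)c(C(C)=O)c2O)c1O | target

**Step count**

Total: 17 steps. Longest linear sequence: 12 steps (steps 1–7 and 13–17).

**Steps most likely to fail**

Step 16 is the most exposed. The aryl anion may be protonated before the 1,3-acyl shift, which would stop the reaction at O-aryl esters. The ring C aryne may also be intercepted by the adjacent benzyloxy oxygen of ring B through a six-membered transition state, and product phenoxide or the acetyl enolate may be arylated by remaining aryne. The fallback separates the two bond formations. Starting from 26, aryne capture at room temperature in MeCN with CsF and a large excess of butanoic acid (conditions under which arynes are simply O-arylated by carboxylic acids) should give the bis(aryl butanoate) F1. Irradiation at 254 nm in MeCN (photo-Fries rearrangement) would then move each acyl group to carbon. In both rings the only open ortho or para position of the ester is the carbon that lost silicon, so the acyl groups can only arrive at C1 and C5', and the sequence rejoins the route at 31.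

Step 14 may suffer from C-benzylation with dearomatisation of the fully substituted ring B, incomplete etherification of the hindered hydroxyls, or base-induced loss of the N–H carbamates. The fallback avoids phenoxides altogether: from 23, a Mitsunobu etherification with benzyl alcohol, PPh3 and diisopropyl azodicarboxylate in THF forms the aryl benzyl ethers under neutral conditions and arrives directly at 24; this detour makes no new compound (F0).

Step 7 may fail through lateral lithiation at the ring methyl group beside the carbamate, anionic migration of the carbamoyl group, or sluggish deprotonation at a carbon flanked by two bulky oxygen substituents. The fallback fixes the site of the carbanion beforehand. From 8, NBS in CH2Cl2 with AcOH (amine protonated) brominates the single free ring position to give the aryl bromide F2. In situ silylation with TMSOTf and TMEDA gives its N,O-bis(trimethylsilyl) derivative F3. Bromine–lithium exchange with n-BuLi at −78 °C then generates the aryllithium exactly at the required carbon, and the same O-to-C silyl shift and work-up lead back to 10.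

**Further compounds**

F1 | step 16 | bis(aryl butanoate): 2,4,6-tris(benzyloxy)acetophenone bearing at C3 the ring C group [2-(benzyloxy)-6-(butanoyloxy)-4-methoxy-3-methylbenzyl] and at C5 the ring A group [2-(benzyloxy)-4-(butanoyloxy)-6-methoxy-5-methylbenzyl] | CC(=O)c1c(OCc2ccccc2)c(Cc2c(OC)c(C)c(OC(=O)CCC)cc2OCc2ccccc2)c(OCc2ccccc2)c(Cc2c(OCc3ccccc3)c(C)c(OC)cc2OC(=O)CCC)c1OCc1ccccc1
F0 | step 14 | none | none
F2 | step 7 | 6-bromo-4-[(dimethylamino)methyl]-5-hydroxy-3-methoxy-2-methylphenyl N-isopropylcarbamate | CN(C)Cc1c(OC)c(C)c(OC(=O)NC(C)C)c(Br)c1O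
F3 | step 7 | N,O-bis(trimethylsilyl) derivative of F2 | CN(C)Cc1c(OC)c(C)c(OC(=O)N(C(C)C)[Si](C)(C)C)c(Br)c1O[Si](C)(C)C
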